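Retrosynthesis: the 7-O–S bond and the 4'-O–benzyl bond are cut first. Ring C is then opened in one stroke at C4a–C4, C4–C3 and O1–C2, giving an o-iodophenol (ring A with O1), carbon monoxide (C4=O) and 4-benzyloxyphenylacetylene (C3, C2, ring B).
Enabling feature: in ring A, C8a (the carbon bearing O1) lies para to C6–OMe, and the oxygens on C5 and C7 mirror each other across the C8a–C6 axis. A 4-methoxyphenol with like groups on O3 and O5 therefore has two identical ortho C–H carbons (future C4a and C8) and a single free OH.
Iodination of that phenol has no regiochemical choice to make, and only this OH can become O1, so the 5,6,7-pattern cannot turn into the 5,7,8-pattern.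
The phenol goes back, through C–O and C–B bonds at the one unflanked C–H, to bis-MOM-protected 2-methoxyresorcinol. The alkyne goes back to 4-benzyloxybenzaldehyde.
Forward: rings A and B are bought as benzenes and ring C is the only ring closed (carbonylative annulation). MOM removal, 7-O-sulfation, debenzylation and Na+/H+ exchange follow.
Stereochemistry: the target has no stereocentre and is achiral. Its only geometric element, C2=C3, is held inside ring C.

Key step: step 6

Remark: because the molecule is achiral, the request for a single enantiomer is met by the constitution alone. The sulfate ester is carried as its sodium salt and converted into the hydrogen sulfate drawn in the target only in the last step.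

Step 1
Reactants: 1 2-methoxyresorcinol
Product: 2 2-methoxy-1,3-bis(methoxymethoxy)benzene
Conditions: NaH (2.5 equiv), MOMCl (2.5 equiv), DMF, 0 °C to rt
Reagents that add atoms: chloromethyl methyl ether (MOMCl), COCCl
Why: Williamson-type O-alkylation of both phenoxides gives two identical acetal ethers that tolerate Ir catalysis, alkaline peroxide, NIS and hot amine and can later be removed together with mild acid.

Step 2
Reactants: 2 2-methoxy-1,3-bis(methoxymethoxy)benzene
Product: 3 2-[4-methoxy-3,5-bis(methoxymethoxy)phenyl]-4,4,5,5-tetramethyl-1,3,2-dioxaborolane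
Conditions: [Ir(OMe)(cod)]2 (1.5 mol %), dtbpy (3 mol %), B2pin2 (1.0 equiv), THF, 80 °C, sealed tube
Reagents that add atoms: bis(pinacolato)diboron, CC1(C)OB(OC1(C)C)B1OC(C)(C)C(C)(C)O1
Why: Hartwig–Miyaura C–H borylation is governed by sterics, and in this 1,2,3-trisubstituted benzene only the C5–H has no ortho neighbour, so a single boronate should form.

Step 3
Reactants: 3 2-[4-methoxy-3,5-bis(methoxymethoxy)phenyl]-4,4,5,5-tetramethyl-1,3,2-dioxaborolane
Product: 4 4-methoxy-3,5-bis(methoxymethoxy)phenol
Conditions: 30% aq H2O2, NaOH (1 equiv), THF, 0 °C, neutral work-up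
Reagents that add atoms: hydrogen peroxide, OO
Why: Oxidation of an arylboronate by hydroperoxide addition to boron and 1,2-aryl shift from B to O places the hydroxyl exactly where boron stood, and the basic medium leaves the MOM ethers alone.

Step 4
Reactants: 4 4-methoxy-3,5-bis(methoxymethoxy)phenol
Product: 5 2-iodo-4-methoxy-3,5-bis(methoxymethoxy)phenol
Conditions: NIS (1.0 equiv, slow addition), MeCN, −20 to 0 °C, dark
Reagents that add atoms: N-iodosuccinimide, O=C1CCC(=O)N1I
Why: In this electrophilic aromatic iodination the para carbon is blocked by OMe and the two ortho carbons are equivalent, so one equivalent of an acid-free I(+) source at low temperature should give one mono-iodide with the MOM ethers intact.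

Step 5
Reactants: 6 4-(benzyloxy)benzaldehyde
Product: 7 1-(benzyloxy)-4-ethynylbenzene
Conditions: dimethyl (1-diazo-2-oxopropyl)phosphonate (1.2 equiv), K2CO3 (2 equiv), MeOH, rt
Reagents that add atoms: Ohira–Bestmann reagent, COP(=O)(OC)C(=[N+]=[N-])C(C)=O
Why: In the Seyferth–Gilbert homologation (Ohira–Bestmann variant) methanolysis frees the diazomethylphosphonate anion, which olefinates the non-enolisable aldehyde, and loss of N2 with a 1,2-hydride shift gives the terminal alkyne without touching the benzyl ether.

Step 6
Reactants: 5 2-iodo-4-methoxy-3,5-bis(methoxymethoxy)phenol; 7 1-(benzyloxy)-4-ethynylbenzene; 8 carbon monoxide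
Product: 11 4'-benzyloxy-6-methoxy-5,7-bis(methoxymethoxy)flavone, via hydroxyaryl ynone 9 (not isolated), via diethylamino enaminone 10 (not isolated)
Conditions: PdCl2(dppf) (5 mol %), CO (20 bar), Et2NH (solvent and base), 120 °C, autoclave, no copper salt
Reagents that add atoms: carbon monoxide (compound 8), [C-]#[O+]; diethylamine, CCNCC (bound only in 10 and released again on ring closure)
Why: Pd(0) inserts into the C–I bond of 5, CO migrates into the aryl–Pd bond (C4a–C4), and the aroyl–Pd species couples with the amine-deprotonated alkyne 7 (C4–C3) to give ynone 9, a copper-free carbonylative Sonogashira coupling. Diethylamine then adds to the β-carbon of 9 to give enaminone 10, and the phenol oxygen displaces the amine there by addition–elimination (O1–C2), so ring C closes in a net 6-endo mode onto the finished ring A. The closest known reaction type is the Pd-catalysed carbonylative annulation of 2-iodophenols with terminal arylacetylenes in diethylamine, an established flavone synthesis. No stereocentre is formed, and the new C2=C3 bond is endocyclic, so its geometry is fixed. Carbonylative coupling must win over direct coupling: the aryl–Pd carbon is flanked by OH and OMOM, which slows hand-over of the bulky acetylide but not uptake of the small CO, and the CO pressure and the absence of copper act in the same direction. 6-endo closure over 5-exo (aurone) closure is secured by the enaminone relay, and regiochemistry is secured by the substrate, since only one oxygen of 5 is free and the other two are MOM ethers.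

Step 7
Reactants: 11 4'-benzyloxy-6-methoxy-5,7-bis(methoxymethoxy)flavone
Product: 12 4'-O-benzylhispidulin (4'-benzyloxy-5,7-dihydroxy-6-methoxyflavone)
Conditions: HCl (1.25 M in MeOH), THF, 45 °C
Reagents that add atoms: none
Why: Acid-catalysed acetal exchange with methanol removes both MOM groups in one operation, while the benzyl and methyl aryl ethers are inert and the acidity stays far below what would open the pyranone (Wessely–Moser rearrangement).

Step 8
Reactants: 12 4'-O-benzylhispidulin
Product: 14 sodium 4'-O-benzylhispidulin 7-sulfate, via pyridinium sulfate salt 13 (not isolated)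
Conditions: SO3·pyridine (2 equiv), DMF, rt; then aq NaHCO3 to pH 7–8, C18 or Sephadex LH-20
Reagents that add atoms: sulfur trioxide–pyridine complex, [O-]S(=O)(=O)[n+]1ccccc1; sodium hydrogen carbonate, [Na+].OC([O-])=O
Why: In this O-sulfation by an SO3–amine complex only the acidic, unchelated 7-OH reacts, because the 5-OH is tied up in the six-membered hydrogen bond to C4=O and the 4'-oxygen is benzylated, and the bicarbonate work-up exchanges pyridinium for sodium so that the acid-labile ester is kept as a neutral salt.

Step 9
Reactants: 14 sodium 4'-O-benzylhispidulin 7-sulfate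
Product: 15 sodium hispidulin 7-sulfate
Conditions: H2 (1 atm), 10% Pd/C, MeOH–H2O (4:1), rt, stopped after one equivalent of H2
Reagents that add atoms: none
Why: Catalytic hydrogenolysis cleaves the aryl benzyl ether at room temperature and one atmosphere well before the conjugated C2=C3 bond of a flavone is reduced, and a sulfate monoester held as its neutral sodium salt is inert to H2/Pd, as is well known for benzyl-protected flavonoid sulfates.

Step 10
Reactants: 15 sodium hispidulin 7-sulfate
Product: 16 hispidulin 7-sulfate (5-hydroxy-2-(4-hydroxyphenyl)-6-methoxy-4-oxo-4H-chromen-7-yl hydrogen sulfate)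
Conditions: Dowex 50WX8 (H+ form), H2O–MeOH (9:1), 0–4 °C, short column, eluate frozen at once and lyophilised
Reagents that add atoms: none
Why: Cation exchange on a sulfonic acid resin swaps Na+ for H+ without touching a covalent bond, and cold, dilute, mainly aqueous solution with short contact and immediate freeze-drying is chosen because the proton form of an aryl sulfate solvolyses under acid catalysis, fastest in water-poor organic media.

Compound list
1 | 2-methoxyresorcinol (2-methoxybenzene-1,3-diol) | COc1c(O)cccc1O | starting material
2 | 2-methoxy-1,3-bis(methoxymethoxy)benzene | COCOc1cccc(OCOC)c1OC | intermediate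
3 | 2-[4-methoxy-3,5-bis(methoxymethoxy)phenyl]-4,4,5,5-tetramethyl-1,3,2-dioxaborolane | COCOc1cc(B2OC(C)(C)C(C)(C)O2)cc(OCOC)c1OC | intermediate
4 | 4-methoxy-3,5-bis(methoxymethoxy)phenol | COCOc1cc(O)cc(OCOC)c1OC | intermediate
5 | 2-iodo-4-methoxy-3,5-bis(methoxymethoxy)phenol | COCOc1cc(O)c(I)c(OCOC)c1OC | intermediate
6 | 4-(benzyloxy)benzaldehyde | O=Cc1ccc(OCc2ccccc2)cc1 | starting material
7 | 1-(benzyloxy)-4-ethynylbenzene | C#Cc1ccc(OCc2ccccc2)cc1 | intermediate
8 | carbon monoxide | [C-]#[O+] | starting material
9 | 3-[4-(benzyloxy)phenyl]-1-[6-hydroxy-3-methoxy-2,4-bis(methoxymethoxy)phenyl]prop-2-yn-1-one (forms in the flask in step 6) | COCOc1cc(O)c(C(=O)C#Cc2ccc(OCc3ccccc3)cc2)c(OCOC)c1OC | intermediate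
10 | (E)-3-[4-(benzyloxy)phenyl]-3-(diethylamino)-1-[6-hydroxy-3-methoxy-2,4-bis(methoxymethoxy)phenyl]prop-2-en-1-one (forms in the flask in step 6; push-pull alkene, configurationally labile) | COCOc1cc(O)c(C(=O)/C=C(/N(CC)CC)c2ccc(OCc3ccccc3)cc2)c(OCOC)c1OC | intermediate
11 | 4'-benzyloxy-6-methoxy-5,7-bis(methoxymethoxy)flavone (2-[4-(benzyloxy)phenyl]-6-methoxy-5,7-bis(methoxymethoxy)-4H-chromen-4-one) | COCOc1cc2oc(-c3ccc(OCc4ccccc4)cc3)cc(=O)c2c(OCOC)c1OC | intermediate
12 | 4'-O-benzylhispidulin (2-[4-(benzyloxy)phenyl]-5,7-dihydroxy-6-methoxy-4H-chromen-4-one) | COc1c(O)cc2oc(-c3ccc(OCc4ccccc4)cc3)cc(=O)c2c1O | intermediate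
13 | pyridinium 2-[4-(benzyloxy)phenyl]-5-hydroxy-6-methoxy-4-oxo-4H-chromen-7-yl sulfate (forms in the flask in step 8) | COc1c(OS(=O)(=O)[O-])cc2oc(-c3ccc(OCc4ccccc4)cc3)cc(=O)c2c1O.c1cc[nH+]cc1 | intermediate
14 | sodium 2-[4-(benzyloxy)phenyl]-5-hydroxy-6-methoxy-4-oxo-4H-chromen-7-yl sulfate | COc1c(OS(=O)(=O)[O-])cc2oc(-c3ccc(OCc4ccccc4)cc3)cc(=O)c2c1O.[Na+] | intermediate
15 | sodium 5-hydroxy-2-(4-hydroxyphenyl)-6-methoxy-4-oxo-4H-chromen-7-yl sulfate | COc1c(OS(=O)(=O)[O-])cc2oc(-c3ccc(O)cc3)cc(=O)c2c1O.[Na+] | intermediate
16 | hispidulin 7-sulfate (achiral) | COc1c(OS(=O)(=O)O)cc2oc(-c3ccc(O)cc3)cc(=O)c2c1O | target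

Total step count: 10.
Longest linear sequence: 9 steps (steps 1–4 and 6–10, from 1 to 16). Step 5 is the one-step side branch to the alkyne.

Steps most likely to fail

1. Step 6. The iodide is electron-rich and doubly ortho-substituted. It may lose iodine by protodehalogenation, the acyl–palladium species may be intercepted by diethylamine (aminocarbonylation), or alkynylation may occur without CO uptake and be followed by furan closure. The fallback brings in the carbonyl carbon on the alkyne partner by polar chemistry instead of as gas. It sets out from 7 and 5. Alkyne 7 is deprotonated (n-BuLi, THF, −78 °C) and acylated with N-methoxy-N-methylcarbamoyl chloride to give N-methoxy-N-methyl-3-[4-(benzyloxy)phenyl]prop-2-ynamide F1. Iodophenol 5 is treated with n-BuLi (2.1 equiv, THF, −78 °C) for O–H deprotonation followed by iodine–lithium exchange. Addition to F1 should then give, after work-up, ynone 9 as an isolated compound. Warm Et2NH in EtOH carries 9 through 10 to 11, where the route is rejoined.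

2. Step 10. The sulfate ester may be lost by acid-catalysed solvolysis inside the strongly acidic resin beads or while the proton form is concentrated. The fallback replaces the resin by a precipitation metathesis that never offers more than one proton per ester. It sets out from 15. Ba(OAc)2 (0.5 equiv) in cold H2O–EtOH should deposit barium bis(hispidulin 7-sulfate) F2. This is suspended in ice water and treated with exactly one equivalent of dilute H2SO4 per barium. The barium sulfate is spun off and the dilute filtrate is freeze-dried directly, which returns to the route at 16.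

3. Step 4. A second iodination at the remaining ortho carbon may compete, and the I(+) source may oxidise the very electron-rich 4-alkoxyphenol ring. The fallback exchanges electrophilic substitution for directed ortho-metalation, in which one equivalent of base limits the reaction to one substitution and no oxidant meets a free phenol. It sets out from 4. ClC(O)NEt2 and NaH in THF give 4-methoxy-3,5-bis(methoxymethoxy)phenyl N,N-diethylcarbamate F3. s-BuLi/TMEDA (THF, −78 °C) lithiates the carbon between the carbamate and a MOM ether, where the two directing groups cooperate and the two such carbons are equivalent. An I2 quench at −78 °C, before any anionic Fries shift, gives 2-iodo-4-methoxy-3,5-bis(methoxymethoxy)phenyl N,N-diethylcarbamate F4. NaOH in refluxing aqueous EtOH cleaves the carbamate and returns to the route at 5.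

Further compounds
F1 | step 6 | N-methoxy-N-methyl-3-[4-(benzyloxy)phenyl]prop-2-ynamide | CON(C)C(=O)C#Cc1ccc(OCc2ccccc2)cc1
F2 | step 10 | barium bis(hispidulin 7-sulfate) | COc1c(OS(=O)(=O)[O-])cc2oc(-c3ccc(O)cc3)cc(=O)c2c1O.COc1c(OS(=O)(=O)[O-])cc2oc(-c3ccc(O)cc3)cc(=O)c2c1O.[Ba+2]
F3 | step 4 | 4-methoxy-3,5-bis(methoxymethoxy)phenyl N,N-diethylcarbamate | CCN(CC)C(=O)Oc1cc(OCOC)c(OC)c(OCOC)c1
F4 | step 4 | 2-iodo-4-methoxy-3,5-bis(methoxymethoxy)phenyl N,N-diethylcarbamate | CCN(CC)C(=O)Oc1cc(OCOC)c(OC)c(OCOC)c1I
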